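## Retrosynthetic overview

- The chromene C3=C4 bond comes last, from a chroman-4-one by reduction and dehydration; the saturated C1′–C2′ link comes from an alkyne by diimide reduction.
- Key disconnection: the C2–C1′ bond and the C2 stereocentre are made together by Cu/bis(oxazoline)-catalysed enantioselective alkynylation of a 4-siloxy-2-methylbenzopyrylium ion (dearomatisation of the pyrylium ring) with a terminal enyne that carries the whole C16 side chain.
- The benzopyrylium ion comes from 6-hydroxy-2-methylchromone, made from 2′,5′-dihydroxyacetophenone and ethyl acetate.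
- The enyne comes from dihydro-β-ionone: ketone to terminal alkyne, Zr-catalysed carboalumination/iodination (E-alkene), Negishi ethynylation.
- Ring order: cyclohexene and benzene rings are bought; the pyranone ring is built (step 4), dearomatised at C2 (step 5) and converted into the 2H-pyran (step 7).

Assumption: C2 of the target is (S) by CIP analysis of the SMILES and the side-chain alkene is E; the facial sense of the Cu/BOX catalyst is assigned by analogy, and the antipodal ligand is used if the first run gives the enantiomer of 13.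

## Route

Step 1
Reactants: 1 dihydro-β-ionone [4-(2,6,6-trimethylcyclohex-1-en-1-yl)butan-2-one]
Product: 3 2-(but-3-yn-1-yl)-1,3,3-trimethylcyclohex-1-ene, via enol diethyl phosphate 2 (not isolated)
Conditions: LDA (1.1 equiv), THF, −78 °C; ClP(O)(OEt)2, −78 °C → rt; LDA (2.3 equiv), −78 °C → rt; H2O
Reagents that add atoms: none
Why: Kinetic deprotonation at the methyl group, O-phosphorylation and double-LDA β-elimination of the terminal enol phosphate give the terminal alkyne (Negishi methyl ketone → alkyne synthesis).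

Step 2
Reactants: 3 2-(but-3-yn-1-yl)-1,3,3-trimethylcyclohex-1-ene
Product: 5 2-[(E)-4-iodo-3-methylbut-3-en-1-yl]-1,3,3-trimethylcyclohex-1-ene, via alkenyl(dimethyl)alane 4 (not isolated)
Conditions: Me3Al (2 equiv), Cp2ZrCl2 (0.25 equiv), CH2Cl2, 0 °C → rt; then I2, THF, −30 → 0 °C
Reagents that add atoms: trimethylaluminium C[Al](C)C; iodine II
Why: Negishi Zr-catalysed carboalumination adds Me and Al syn across the terminal alkyne (Al at the terminus), and iodinolysis with retention fixes the E-trisubstituted alkene; the tetrasubstituted ring alkene is inert.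

Step 3
Reactants: 5 2-[(E)-4-iodo-3-methylbut-3-en-1-yl]-1,3,3-trimethylcyclohex-1-ene
Product: 6 2-[(E)-3-methylhex-3-en-5-yn-1-yl]-1,3,3-trimethylcyclohex-1-ene
Conditions: HC≡CMgBr (2 equiv), ZnBr2 (2 equiv), THF, 0 °C; then 5, Pd(PPh3)4 (5 mol %), rt
Reagents that add atoms: ethynylmagnesium bromide C#C[Mg]Br
Why: Negishi coupling of ethynylzinc bromide with the alkenyl iodide gives the terminal 1,3-enyne directly, with retention of the E geometry.

Step 4
Reactants: 7 2′,5′-dihydroxyacetophenone
Product: 9 6-hydroxy-2-methyl-4H-chromen-4-one, via 1,3-diketone 8 (not isolated)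
Conditions: NaH (4.5 equiv), EtOAc (excess), THF, reflux; then conc. HCl, AcOH, 100 °C
Reagents that add atoms: ethyl acetate CCOC(C)=O
Why: Claisen condensation of the ketone enolate with ethyl acetate gives the o-hydroxyaryl 1,3-diketone, which cyclodehydrates under acid to the 2-methylchromone (classical chromone synthesis).

Step 5
Reactants: 9 6-hydroxy-2-methyl-4H-chromen-4-one; 6 2-[(E)-3-methylhex-3-en-5-yn-1-yl]-1,3,3-trimethylcyclohex-1-ene
Product: 13 (R)-6-hydroxy-2-methyl-2-[(E)-4-methyl-6-(2,6,6-trimethylcyclohex-1-en-1-yl)hex-3-en-1-yn-1-yl]chroman-4-one, via 6-silyloxychromone 10 (not isolated), via benzopyrylium triflate 11 (not isolated), via bis-silyl enol ether adduct 12 (not isolated)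
Conditions: 9, TBSOTf (2.3 equiv), 2,6-lutidine (1.05 equiv), neat, 60 °C, 1 h; then added to CuI (10 mol %), indane-derived bis(oxazoline) L* (12 mol %), 6 (1.0 equiv, 11 in 1.3-fold excess), i-Pr2NEt (2.5 equiv), PhMe, −78 °C, 48 h; then KHF2, MeOH, rt
Reagents that add atoms: none
Why: Enantioselective Cu(I)/BOX-catalysed alkynylation of a 2-methyl-4-siloxybenzopyrylium triflate (a known route to tertiary-ether stereocentres): the chiral copper acetylide adds to the Si face of C2 of the planar cation, dearomatising the pyrylium ring and setting the quaternary centre, and mildly acidic KHF2/MeOH then cleaves the silyl enol ether and the aryl silyl ether without enolate-mediated ring opening.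

Step 6
Reactants: 13 (R)-6-hydroxy-2-methyl-2-[(E)-4-methyl-6-(2,6,6-trimethylcyclohex-1-en-1-yl)hex-3-en-1-yn-1-yl]chroman-4-one
Product: 14 (S)-6-hydroxy-2-methyl-2-[(E)-4-methyl-6-(2,6,6-trimethylcyclohex-1-en-1-yl)hex-3-en-1-yl]chroman-4-one
Conditions: KO2CN=NCO2K (10 equiv), AcOH (slow addition), MeOH/pyridine, 0 °C → rt, stopped when the diene intermediate is consumed
Reagents that add atoms: none
Why: Diimide reduction takes the alkyne through the cis-alkene to the alkane, while the tri- and tetrasubstituted alkenes react far more slowly and the ketone not at all; the stereocentre is untouched, and its descriptor changes from R to S only because the CIP priorities change.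

Step 7
Reactants: 14 (S)-6-hydroxy-2-methyl-2-[(E)-4-methyl-6-(2,6,6-trimethylcyclohex-1-en-1-yl)hex-3-en-1-yl]chroman-4-one
Product: 16 (S)-2-methyl-2-[(E)-4-methyl-6-(2,6,6-trimethylcyclohex-1-en-1-yl)hex-3-en-1-yl]-2H-chromen-6-ol, via chroman-4-ol 15 (not isolated)
Conditions: NaBH4, MeOH, 0 °C; aqueous NH4Cl, crude; then p-TsOH·H2O (5 mol %), PhMe, 60 °C, 30 min, in the dark
Reagents that add atoms: none
Why: Borohydride reduction gives the benzylic chroman-4-ol (both C4 epimers converge), and acid-catalysed E1 dehydration through the O1-stabilised benzylic cation gives the conjugated 2H-chromene; C2 is not involved, and short, dark conditions avoid electrocyclic ring-opening racemisation.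

## Compound list

1 | dihydro-β-ionone, 4-(2,6,6-trimethylcyclohex-1-en-1-yl)butan-2-one | CC(=O)CCC1=C(C)CCCC1(C)C | starting material
2 | diethyl 4-(2,6,6-trimethylcyclohex-1-en-1-yl)but-1-en-2-yl phosphate (formed in the flask) | C=C(CCC1=C(C)CCCC1(C)C)OP(=O)(OCC)OCC | intermediate
3 | 2-(but-3-yn-1-yl)-1,3,3-trimethylcyclohex-1-ene | C#CCCC1=C(C)CCCC1(C)C | intermediate
4 | dimethyl[(E)-2-methyl-4-(2,6,6-trimethylcyclohex-1-en-1-yl)but-1-en-1-yl]alane (formed in the flask) | C[Al](C)/C=C(\C)CCC1=C(C)CCCC1(C)C | intermediate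
5 | 2-[(E)-4-iodo-3-methylbut-3-en-1-yl]-1,3,3-trimethylcyclohex-1-ene | I/C=C(\C)CCC1=C(C)CCCC1(C)C | intermediate
6 | 2-[(E)-3-methylhex-3-en-5-yn-1-yl]-1,3,3-trimethylcyclohex-1-ene | C#C/C=C(\C)CCC1=C(C)CCCC1(C)C | intermediate
7 | 2′,5′-dihydroxyacetophenone | CC(=O)c1cc(O)ccc1O | starting material
8 | 1-(2,5-dihydroxyphenyl)butane-1,3-dione (formed in the flask) | CC(=O)CC(=O)c1cc(O)ccc1O | intermediate
9 | 6-hydroxy-2-methyl-4H-chromen-4-one | Cc1cc(=O)c2cc(O)ccc2o1 | intermediate
10 | 6-[(tert-butyldimethylsilyl)oxy]-2-methyl-4H-chromen-4-one (formed in the flask) | Cc1cc(=O)c2cc(O[Si](C)(C)C(C)(C)C)ccc2o1 | intermediate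
11 | 4,6-bis[(tert-butyldimethylsilyl)oxy]-2-methylchromenylium trifluoromethanesulfonate (formed in the flask) | Cc1cc(O[Si](C)(C)C(C)(C)C)c2cc(O[Si](C)(C)C(C)(C)C)ccc2[o+]1.[O-]S(=O)(=O)C(F)(F)F | intermediate
12 | (R)-4,6-bis[(tert-butyldimethylsilyl)oxy]-2-methyl-2-[(E)-4-methyl-6-(2,6,6-trimethylcyclohex-1-en-1-yl)hex-3-en-1-yn-1-yl]-2H-chromene (formed in the flask) | CC1=C(CC/C(C)=C/C#C[C@@]2(C)C=C(O[Si](C)(C)C(C)(C)C)c3cc(O[Si](C)(C)C(C)(C)C)ccc3O2)C(C)(C)CCC1 | intermediate
13 | (R)-6-hydroxy-2-methyl-2-[(E)-4-methyl-6-(2,6,6-trimethylcyclohex-1-en-1-yl)hex-3-en-1-yn-1-yl]chroman-4-one | CC1=C(CC/C(C)=C/C#C[C@@]2(C)CC(=O)c3cc(O)ccc3O2)C(C)(C)CCC1 | intermediate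
14 | (S)-6-hydroxy-2-methyl-2-[(E)-4-methyl-6-(2,6,6-trimethylcyclohex-1-en-1-yl)hex-3-en-1-yl]chroman-4-one | CC1=C(CC/C(C)=C/CC[C@@]2(C)CC(=O)c3cc(O)ccc3O2)C(C)(C)CCC1 | intermediate
15 | (2S,4RS)-2-methyl-2-[(E)-4-methyl-6-(2,6,6-trimethylcyclohex-1-en-1-yl)hex-3-en-1-yl]chromane-4,6-diol (C4 epimer mixture, crude) | CC1=C(CC/C(C)=C/CC[C@@]2(C)CC(O)c3cc(O)ccc3O2)C(C)(C)CCC1 | intermediate
16 | (S)-2-methyl-2-[(E)-4-methyl-6-(2,6,6-trimethylcyclohex-1-en-1-yl)hex-3-en-1-yl]-2H-chromen-6-ol | CC1=C(CC/C(C)=C/CC[C@@]2(C)C=Cc3cc(O)ccc3O2)C(C)(C)CCC1 | target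

## Step count and risks

Total steps: 7. Longest linear sequence: 6 (steps 1, 2, 3, 5, 6, 7).

The three steps most likely to fail are steps 5, 6 and 7.

Step 5 (key alkynylation): a conjugated enyne as the copper acetylide partner and the in-flask bis-silylated hydroxychromone are extensions of the known scope, so yield or ee may be low. The fallback sets out from 9 and returns at 13. It separates the stereo-defining event from the chain attachment: 9 is converted into 11 as before and alkynylated under the same Cu/BOX conditions with trimethylsilylacetylene, a simple silyl alkyne. This gives the silyl enol ether (R)-4,6-bis[(tert-butyldimethylsilyl)oxy]-2-methyl-2-[(trimethylsilyl)ethynyl]-2H-chromene F1, which is not isolated. Buffered TBAF/AcOH in THF at 0 °C removes all three silyl groups to give (R)-2-ethynyl-6-hydroxy-2-methylchroman-4-one F2. Sonogashira coupling of F2 with vinyl iodide 5 (PdCl2(PPh3)2, CuI, Et3N, THF, rt) then gives 13, so step 3 is no longer needed.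

Step 6 (diimide reduction): the margin between the hindered cis-disubstituted alkene of the intermediate diene and the trisubstituted alkene may be too small, giving over-reduced material that is hard to separate. The fallback sets out from 9 and 5 and returns at 15. It forms the C2′–C3′ bond by sp3–sp2 coupling, so no alkyne is ever reduced next to the trisubstituted alkene. The ethynyl ketone (R)-2-ethynyl-6-hydroxy-2-methylchroman-4-one F2 is made from 9 as described above. Lindlar semi-hydrogenation (H2, Pd/CaCO3–Pb, quinoline, EtOAc) gives (R)-6-hydroxy-2-methyl-2-vinylchroman-4-one F3. NaBH4 in MeOH gives (2R,4RS)-2-methyl-2-vinylchromane-4,6-diol F4. Hydroboration with 9-BBN (3.3 equiv, THF; the two OH groups are transiently O-borylated and freed again by the aqueous base) gives (2S,4RS)-2-[2-(9-borabicyclo[3.3.1]nonan-9-yl)ethyl]-2-methylchromane-4,6-diol F5. B-alkyl Suzuki coupling of F5 in the same flask with vinyl iodide 5 (Pd(dppf)Cl2, aqueous K3PO4, THF/DMF, rt to 50 °C) gives 15, which is dehydrated as in step 7.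

Step 7 (acidic dehydration): the benzylic cation could be trapped by the side-chain alkene, or the acid could isomerise the polyene. The fallback sets out from 15 (isolated after the NaBH4 reduction) and returns at 16. It replaces the E1 process by a concerted syn-elimination under non-acidic conditions. Phenol-selective silylation (TBSCl, imidazole, DMF, 0 °C) gives (2S,4RS)-6-[(tert-butyldimethylsilyl)oxy]-2-methyl-2-[(E)-4-methyl-6-(2,6,6-trimethylcyclohex-1-en-1-yl)hex-3-en-1-yl]chroman-4-ol F6. Burgess reagent (PhMe, 50 °C) gives (S)-tert-butyldimethyl({2-methyl-2-[(E)-4-methyl-6-(2,6,6-trimethylcyclohex-1-en-1-yl)hex-3-en-1-yl]-2H-chromen-6-yl}oxy)silane F7. TBAF (THF, 0 °C) then gives 16.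

## Further compounds

F1 | step 5 | (R)-4,6-bis[(tert-butyldimethylsilyl)oxy]-2-methyl-2-[(trimethylsilyl)ethynyl]-2H-chromene | C[Si](C)(C)C#C[C@@]1(C)C=C(O[Si](C)(C)C(C)(C)C)c2cc(O[Si](C)(C)C(C)(C)C)ccc2O1
F2 | step 5 | (R)-2-ethynyl-6-hydroxy-2-methylchroman-4-one | C#C[C@@]1(C)CC(=O)c2cc(O)ccc2O1
F3 | step 6 | (R)-6-hydroxy-2-methyl-2-vinylchroman-4-one | C=C[C@@]1(C)CC(=O)c2cc(O)ccc2O1
F4 | step 6 | (2R,4RS)-2-methyl-2-vinylchromane-4,6-diol | C=C[C@@]1(C)CC(O)c2cc(O)ccc2O1
F5 | step 6 | (2S,4RS)-2-[2-(9-borabicyclo[3.3.1]nonan-9-yl)ethyl]-2-methylchromane-4,6-diol | B1(CC[C@@]2(C)CC(O)c3cc(O)ccc3O2)C2CCCC1CCC2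
F6 | step 7 | (2S,4RS)-6-[(tert-butyldimethylsilyl)oxy]-2-methyl-2-[(E)-4-methyl-6-(2,6,6-trimethylcyclohex-1-en-1-yl)hex-3-en-1-yl]chroman-4-ol | CC1=C(CC/C(C)=C/CC[C@@]2(C)CC(O)c3cc(O[Si](C)(C)C(C)(C)C)ccc3O2)C(C)(C)CCC1
F7 | step 7 | (S)-tert-butyldimethyl({2-methyl-2-[(E)-4-methyl-6-(2,6,6-trimethylcyclohex-1-en-1-yl)hex-3-en-1-yl]-2H-chromen-6-yl}oxy)silane | CC1=C(CC/C(C)=C/CC[C@@]2(C)C=Cc3cc(O[Si](C)(C)C(C)(C)C)ccc3O2)C(C)(C)CCC1
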